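**Retrosynthetic overview**
1. The last disconnection is the depside ester C–O bond between the ring A carbonyl and the C4 oxygen of ring B. It gives an O-benzyl ring A acid and a ring B phenol carrying a benzyl ester; both benzyl groups leave in one final hydrogenolysis.
2. The strategy rests on this feature of ring B: the carboxyl carbon C1 lies between C2 (OMe) and C6 (pentyl), with the C4 oxygen para to C1. The adjacent pair C1/C6 is read as the former triple bond of a 3-methoxy-5-silyloxybenzyne; C6–pentyl and C1–CO2H are made in one flask by carbomagnesiation and carboxylation.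
3. The aryne comes from the triisopropylsilyl ether of 4-fluoro-3-methoxyphenol, metalated at the only C–H next to fluorine.
4. The ring A acid comes from olivetol by formylation, 4-O-methylation, 2-O-benzylation and aldehyde oxidation.
5. No ring is built; both benzene rings are bought. Order: ring B (steps 1–4), ring A (steps 5–8), union (step 9), deprotection (step 10).

Key step: step 2

Assumption: pentylmagnesium bromide is taken as the commercial ether solution (it is equally made in one operation from 1-bromopentane and magnesium). The target has no stereocentre, so no stereocontrol is required.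

**Step 1**
Reactants: 1 4-fluoro-3-methoxyphenol
Product: 2 (4-fluoro-3-methoxyphenoxy)triisopropylsilane
Conditions: i-Pr3SiCl, imidazole, DMF, rt
Reagents that add atoms: chlorotriisopropylsilane, CC(C)[Si](Cl)(C(C)C)C(C)C
Why: Imidazole-mediated O-silylation of a phenol gives a bulky, non-acidic, poorly coordinating silyl ether that tolerates organolithium and Grignard reagents.

**Step 2**
Reactants: 2 (4-fluoro-3-methoxyphenoxy)triisopropylsilane; 3 pentylmagnesium bromide
Product: 7 2-methoxy-6-pentyl-4-(triisopropylsilyloxy)benzoic acid, via aryllithium 4 (not isolated), via aryne 5 (not isolated), via arylmagnesium bromide 6 (not isolated)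
Conditions: n-BuLi (0.95 equiv), N,N,N',N'',N''-pentamethyldiethylenetriamine (PMDTA), THF, −78 °C; then 3 (3 equiv, Et2O), −78 °C → rt → 45 °C; then dry CO2, −20 °C → rt; cold 1 M HCl
Reagents that add atoms: carbon dioxide, O=C=O
Why: n-BuLi deaggregated by PMDTA acts under acidity control and should remove the single ring proton beside fluorine, since the other activated site is wedged between OMe and the bulky, weakly coordinating silyloxy group; on warming, aryllithium 4 (or the aryl magnesium species formed from it by exchange with 3) expels fluoride to give aryne 5. Pentylmagnesium bromide then adds across the strained triple bond with pentyl going to the carbon remote from OMe, because this places the new carbon–magnesium bond beside the inductively withdrawing, magnesium-coordinating methoxy group, and the resulting arylmagnesium bromide 6 is carboxylated at that carbon by CO2. The closest known reaction type is the alkylation–carboxylation of fluoroanisoles through 3-methoxybenzynes, in which an alkyl organometallic adds to the aryne and the aryl metal is trapped by an electrophile. No ring is closed and no stereocentre is formed. Two selectivities are needed: a single aryne (secured because fluorine has only one ortho hydrogen, its other neighbour carrying OMe) and a single sense of addition (governed by the methoxy group next to the triple bond; the remote silyloxy group exerts only a weaker, opposing inductive bias). A slight deficit of n-BuLi keeps butyl from competing with pentyl for the aryne, and the excess of 3 suppresses addition of the aryl metals 4 and 6 to the aryne.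

**Step 3**
Reactants: 7 2-methoxy-6-pentyl-4-(triisopropylsilyloxy)benzoic acid
Product: 8 benzyl 2-methoxy-6-pentyl-4-(triisopropylsilyloxy)benzoate
Conditions: BnBr, KHCO3, DMF, rt
Reagents that add atoms: benzyl bromide, BrCc1ccccc1
Why: SN2 O-alkylation of the potassium carboxylate is insensitive to the two ortho substituents that would block Fischer esterification, and the weak base KHCO3 should leave the aryl silyl ether intact.

**Step 4**
Reactants: 8 benzyl 2-methoxy-6-pentyl-4-(triisopropylsilyloxy)benzoate
Product: 9 benzyl 4-hydroxy-2-methoxy-6-pentylbenzoate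
Conditions: Bu4NF, AcOH, THF, 0 °C → rt
Reagents that add atoms: none
Why: Fluoride-driven desilylation (formation of the strong Si–F bond), buffered with acetic acid so that the phenoxide is protonated at once and the benzyl ester is not attacked.

**Step 5**
Reactants: 10 olivetol (5-pentylbenzene-1,3-diol)
Product: 12 2,4-dihydroxy-6-pentylbenzaldehyde, via iminium chloride 11 (not isolated)
Conditions: POCl3, DMF, 0 °C → rt; then H2O, 50 °C
Reagents that add atoms: N,N-dimethylformamide, CN(C)C=O; water, O
Why: Vilsmeier–Haack formylation, in which the chloroiminium ion from DMF and POCl3 attacks the resorcinol ring para to one hydroxyl and ortho to the other (the usual site for 5-alkylresorcinols), and water hydrolyses the iminium salt to the aldehyde.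

**Step 6**
Reactants: 12 2,4-dihydroxy-6-pentylbenzaldehyde
Product: 13 2-hydroxy-4-methoxy-6-pentylbenzaldehyde
Conditions: MeI (1.05 equiv), K2CO3 (1.1 equiv), acetone, rt → 40 °C
Reagents that add atoms: iodomethane, CI
Why: Williamson etherification limited to one equivalent, selective because the 4-hydroxyl is the more acidic, free phenol while the 2-hydroxyl is held in a hydrogen bond to the aldehyde carbonyl and reacts far more slowly.

**Step 7**
Reactants: 13 2-hydroxy-4-methoxy-6-pentylbenzaldehyde
Product: 14 2-(benzyloxy)-4-methoxy-6-pentylbenzaldehyde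
Conditions: BnBr, K2CO3, DMF, 60 °C
Reagents that add atoms: benzyl bromide, BrCc1ccccc1
Why: Williamson benzylation of the remaining chelated phenol under more forcing conditions masks it against self-acylation in the later esterification.

**Step 8**
Reactants: 14 2-(benzyloxy)-4-methoxy-6-pentylbenzaldehyde
Product: 15 2-(benzyloxy)-4-methoxy-6-pentylbenzoic acid
Conditions: NaClO2, NaH2PO4, 2-methyl-2-butene, t-BuOH/H2O, rt
Reagents that add atoms: sodium chlorite, [Na+].[O-]Cl=O
Why: Pinnick oxidation converts the aryl aldehyde into the acid through a chlorite adduct that fragments to the acid and HOCl, and the alkene scavenger removes HOCl before it can chlorinate the electron-rich ring.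

**Step 9**
Reactants: 15 2-(benzyloxy)-4-methoxy-6-pentylbenzoic acid; 9 benzyl 4-hydroxy-2-methoxy-6-pentylbenzoate
Product: 17 benzyl 4-{[2-(benzyloxy)-4-methoxy-6-pentylbenzoyl]oxy}-2-methoxy-6-pentylbenzoate, via mixed trifluoroacetic anhydride 16 (not isolated)
Conditions: (CF3CO)2O, toluene, rt
Reagents that add atoms: none
Why: Mixed-anhydride esterification, in which trifluoroacetic anhydride turns the di-ortho-substituted acid into an acylium-like mixed anhydride that the unhindered 4-hydroxyl of 9 attacks at the aroyl carbon, a mode of activation suited to hindered aryl acids and phenols.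

**Step 10**
Reactants: 17 benzyl 4-{[2-(benzyloxy)-4-methoxy-6-pentylbenzoyl]oxy}-2-methoxy-6-pentylbenzoate
Product: 18 2'-O-methylperlatolic acid (4-[(2-hydroxy-4-methoxy-6-pentylbenzoyl)oxy]-2-methoxy-6-pentylbenzoic acid)
Conditions: H2 (1 atm), 10% Pd/C, EtOAc, rt
Reagents that add atoms: none
Why: Heterogeneous catalytic hydrogenolysis cleaves both benzylic C–O bonds (the ring A benzyl ether and the ring B benzyl ester), while the aryl ester joining the rings has no benzylic C–O bond and is inert.

**Compound list**
1 | 4-fluoro-3-methoxyphenol | COc1cc(O)ccc1F | starting material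
2 | (4-fluoro-3-methoxyphenoxy)triisopropylsilane | COc1cc(O[Si](C(C)C)(C(C)C)C(C)C)ccc1F | intermediate
3 | pentylmagnesium bromide | CCCCC[Mg]Br | starting material
4 | [2-fluoro-3-methoxy-5-(triisopropylsilyloxy)phenyl]lithium | COc1cc(O[Si](C(C)C)(C(C)C)C(C)C)cc([Li])c1F | intermediate
5 | 3-methoxy-5-(triisopropylsilyloxy)benzyne (1,2-didehydro-3-methoxy-5-(triisopropylsilyloxy)benzene) | COC1=CC(O[Si](C(C)C)(C(C)C)C(C)C)=CC#C1 | intermediate
6 | [2-methoxy-6-pentyl-4-(triisopropylsilyloxy)phenyl]magnesium bromide | CCCCCc1cc(O[Si](C(C)C)(C(C)C)C(C)C)cc(OC)c1[Mg]Br | intermediate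
7 | 2-methoxy-6-pentyl-4-(triisopropylsilyloxy)benzoic acid | CCCCCc1cc(O[Si](C(C)C)(C(C)C)C(C)C)cc(OC)c1C(=O)O | intermediate
8 | benzyl 2-methoxy-6-pentyl-4-(triisopropylsilyloxy)benzoate | CCCCCc1cc(O[Si](C(C)C)(C(C)C)C(C)C)cc(OC)c1C(=O)OCc1ccccc1 | intermediate
9 | benzyl 4-hydroxy-2-methoxy-6-pentylbenzoate | CCCCCc1cc(O)cc(OC)c1C(=O)OCc1ccccc1 | intermediate
10 | olivetol (5-pentylbenzene-1,3-diol) | CCCCCc1cc(O)cc(O)c1 | starting material
11 | N-[(2,4-dihydroxy-6-pentylphenyl)methylidene]-N-methylmethanaminium chloride | CCCCCc1cc(O)cc(O)c1C=[N+](C)C.[Cl-] | intermediate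
12 | 2,4-dihydroxy-6-pentylbenzaldehyde | CCCCCc1cc(O)cc(O)c1C=O | intermediate
13 | 2-hydroxy-4-methoxy-6-pentylbenzaldehyde | CCCCCc1cc(OC)cc(O)c1C=O | intermediate
14 | 2-(benzyloxy)-4-methoxy-6-pentylbenzaldehyde | CCCCCc1cc(OC)cc(OCc2ccccc2)c1C=O | intermediate
15 | 2-(benzyloxy)-4-methoxy-6-pentylbenzoic acid | CCCCCc1cc(OC)cc(OCc2ccccc2)c1C(=O)O | intermediate
16 | 2-(benzyloxy)-4-methoxy-6-pentylbenzoic trifluoroacetic anhydride | CCCCCc1cc(OC)cc(OCc2ccccc2)c1C(=O)OC(=O)C(F)(F)F | intermediate
17 | benzyl 4-{[2-(benzyloxy)-4-methoxy-6-pentylbenzoyl]oxy}-2-methoxy-6-pentylbenzoate | CCCCCc1cc(OC)cc(OCc2ccccc2)c1C(=O)Oc1cc(CCCCC)c(C(=O)OCc2ccccc2)c(OC)c1 | intermediate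
18 | 2'-O-methylperlatolic acid | CCCCCc1cc(OC)cc(O)c1C(=O)Oc1cc(CCCCC)c(C(=O)O)c(OC)c1 | target

**Step count**
Total: 10 steps. Longest linear sequence: 6 steps (1 → 2 → 7 → 8 → 9 → 17 → 18, or equally 10 → 12 → 13 → 14 → 15 → 17 → 18).

**Steps most likely to fail**

Step 2. The risks are metalation at a ring position other than the one beside fluorine, sluggish loss of fluoride once the aryl metal has exchanged to magnesium, delivery of pentyl to the wrong end of the aryne, and consumption of the aryne by aryl metal to give biaryls. A deuterium quench of an aliquot after the metalation would show the site of deprotonation before the Grignard reagent is committed. Fallback, setting out from aldehyde 12 and avoiding the aryne altogether: the non-chelated 4-hydroxyl is protected chemoselectively (MOMCl, i-Pr2NEt, CH2Cl2, 0 °C) to give 2-hydroxy-4-(methoxymethoxy)-6-pentylbenzaldehyde F1. Methylation of the remaining hydroxyl (MeI, K2CO3, DMF) gives 2-methoxy-4-(methoxymethoxy)-6-pentylbenzaldehyde F2. Pinnick oxidation (NaClO2, NaH2PO4, 2-methyl-2-butene) gives 2-methoxy-4-(methoxymethoxy)-6-pentylbenzoic acid F3. Benzylation (BnBr, KHCO3, DMF) gives benzyl 2-methoxy-4-(methoxymethoxy)-6-pentylbenzoate F4. Acidic acetal cleavage (HCl, THF/H2O, 40 °C) then returns to the route at phenol 9.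

Step 9. The risks are Friedel–Crafts C-acylation of the electron-rich rings by the acylium-like mixed anhydride, and acid-promoted loss of the ortho benzyl ether in the trifluoroacetic acid formed. Fallback, setting out from acid 15 and working under basic conditions: oxalyl chloride with catalytic DMF in CH2Cl2 gives 2-(benzyloxy)-4-methoxy-6-pentylbenzoyl chloride F5. This is added to the sodium phenoxide of 9 (NaH, THF, 0 °C → rt), which should undergo clean O-acylation and return to the route at diester 17.

Step 5. The risks are formylation at the position between the two hydroxyls and double formylation, which would give isomer mixtures that are tedious to separate. Fallback, setting out from olivetol 10 and installing the carboxyl carbon directly: carboxylation with magnesium methyl carbonate (MeOMgOCO2Me, DMF, 120 °C) gives 2,4-dihydroxy-6-pentylbenzoic acid F6. Methylation of the carboxyl and the free 4-hydroxyl (MeI, 2.1 equiv, K2CO3, acetone) leaves the chelated 2-hydroxyl and gives methyl 2-hydroxy-4-methoxy-6-pentylbenzoate F7. Benzylation (BnBr, K2CO3, DMF, 60 °C) gives methyl 2-(benzyloxy)-4-methoxy-6-pentylbenzoate F8. Saponification of the hindered ester (KOH, DMSO/H2O, 90 °C) returns to the route at acid 15.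

**Further compounds**
F1 | step 2 | 2-hydroxy-4-(methoxymethoxy)-6-pentylbenzaldehyde | CCCCCc1cc(OCOC)cc(O)c1C=O
F2 | step 2 | 2-methoxy-4-(methoxymethoxy)-6-pentylbenzaldehyde | CCCCCc1cc(OCOC)cc(OC)c1C=O
F3 | step 2 | 2-methoxy-4-(methoxymethoxy)-6-pentylbenzoic acid | CCCCCc1cc(OCOC)cc(OC)c1C(=O)O
F4 | step 2 | benzyl 2-methoxy-4-(methoxymethoxy)-6-pentylbenzoate | CCCCCc1cc(OCOC)cc(OC)c1C(=O)OCc1ccccc1
F5 | step 9 | 2-(benzyloxy)-4-methoxy-6-pentylbenzoyl chloride | CCCCCc1cc(OC)cc(OCc2ccccc2)c1C(=O)Cl
F6 | step 5 | 2,4-dihydroxy-6-pentylbenzoic acid (olivetolic acid) | CCCCCc1cc(O)cc(O)c1C(=O)O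
F7 | step 5 | methyl 2-hydroxy-4-methoxy-6-pentylbenzoate | CCCCCc1cc(OC)cc(O)c1C(=O)OC
F8 | step 5 | methyl 2-(benzyloxy)-4-methoxy-6-pentylbenzoate | CCCCCc1cc(OC)cc(OCc2ccccc2)c1C(=O)OC
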